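**Retrosynthetic overview**
- Feature: rings A (C4a, C5, C6, C7, C8, C8a) and A'' are both phloroglucinol rings fused to a 2-aryl-4-pyranone, with oxygen on C5, C7 and C8a. The only methyl ether (C7) is meta to the chelated 5-OH and next to axis carbon C8, and axis carbon C6'' lies between 5''-OH and 7''-OH. These are the oxygen patterns of a 1,3-dimethoxy-1-silyloxy diene and of a 1-methoxy-1,3-bis(silyloxy) diene.
- Last step: hydrogenolysis of the 4'- and 4'''-benzyl ethers.
- Key disconnection: C8–C8a, C5–C4a, C8''–C8a'' and C5''–C4a'' are cut together. This leaves a tris-silylated tetraene (two dienes joined C8–C6'') and two molecules of 2-[4-(benzyloxy)phenyl]-5-bromo-4-pyranone, joined by a twofold formal [4+2] annulation with loss of HBr and methanol.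
- The axis bond C8–C6'' is made first, as an sp3–sp3 bond, by alkylating methyl acetoacetate with methyl 4-bromo-3-methoxycrotonate. Three O-silylations then give the tetraene.
- Ring order: rings C and C'' first (the bromopyranone, from an α-bromo enaminone and 4-(benzyloxy)benzoyl chloride), then rings A'' and A in one flask.

Key step: step 6

Assumption: the target SMILES carries no descriptor for the C8–C6'' axis, so the racemic atropisomer mixture is taken as the target; unprimed locants denote the 8-linked 7-methoxyflavone unit and doubly primed locants the 6''-linked unit.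

**Step 1**
Reactants: 1 methyl acetoacetate (1.5 equiv); 2 methyl (E)-4-bromo-3-methoxybut-2-enoate
Product: 3 dimethyl (2E)-5-acetyl-3-methoxyhex-2-enedioate (racemic at C5, labile)
Conditions: NaH (1.4 equiv), THF, 0 °C → rt
Reagents that add atoms: none
Why: SN2 C-alkylation of the stabilised sodium enolate (acetoacetic ester alkylation) at the primary allylic bromide, run with excess 1 to suppress dialkylation, leaves the alkene geometry untouched and gives a C5 centre that is later planarised.

**Step 2**
Reactants: 3 dimethyl (2E)-5-acetyl-3-methoxyhex-2-enedioate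
Product: 4 dimethyl (2E)-3-methoxy-5-[1-(trimethylsilyloxy)ethylidene]hex-2-enedioate (geometry of the new double bond immaterial)
Conditions: TMSCl (1.5 equiv), Et3N (1.6 equiv), toluene, rt, 48 h; filtration under Ar
Reagents that add atoms: chlorotrimethylsilane, C[Si](C)(C)Cl
Why: Silyl enol ether formation from the enolised β-keto ester under amine base masks the most acidic site, so that the next step needs only two kinetic deprotonations.

**Step 3**
Reactants: 4 dimethyl (2E)-3-methoxy-5-[1-(trimethylsilyloxy)ethylidene]hex-2-enedioate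
Product: 5 (3Z)-1,3-dimethoxy-5-[methoxy(trimethylsilyloxy)methylidene]-1,6-bis(trimethylsilyloxy)hepta-1,3,6-triene (the tetraene; C6 and C6'' trans across C7=C8, ketene acetal geometries immaterial)
Conditions: LDA (2.4 equiv), TMSCl (3 equiv, present from the start), THF, −78 → 0 °C; hexane, filtration under Ar, used crude
Reagents that add atoms: chlorotrimethylsilane, C[Si](C)(C)Cl
Why: γ-Deprotonation of the β-methoxy enoate and of the β-silyloxy enoate with LDA, with O-silylation of each dienolate as it forms (in situ quench), is the standard entry to 1-alkoxy-1-silyloxy-3-oxybutadienes, and the bulky C6'' group should end trans to C6 across C7=C8, which also rules out a 6π-electrocyclisation.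

**Step 4**
Reactants: 6 (E)-4-(dimethylamino)but-3-en-2-one
Product: 7 (Z)-3-bromo-4-(dimethylamino)but-3-en-2-one
Conditions: NBS (1.0 equiv), CH2Cl2, 0 °C; aq. NaHCO3 wash
Reagents that add atoms: N-bromosuccinimide, O=C1CCC(=O)N1Br
Why: Electrophilic α-halogenation of a push–pull enaminone occurs at its nucleophilic α-carbon, and loss of the proton from the iminium ion restores the enaminone.

**Step 5**
Reactants: 7 (Z)-3-bromo-4-(dimethylamino)but-3-en-2-one (2 equiv); 8 4-(benzyloxy)benzoyl chloride
Product: 10 2-[4-(benzyloxy)phenyl]-5-bromo-4H-pyran-4-one, via bromo enaminodiketone 9 (not isolated)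
Conditions: LiHMDS (2 equiv), THF, −78 °C; 8 (1 equiv), −78 → −20 °C; then 2 M HCl, THF, rt
Reagents that add atoms: none
Why: C-aroylation of the kinetic methyl enolate of an enaminone followed by acid-induced addition–elimination of the aryl-ketone enol oxygen at the aminomethine carbon (γ-pyranone synthesis by enaminone-anion acylation) brings C6 and the bromine in ready-made with 7, which fixes Br at C5 and avoids aminomethylenating a 1-aryl-1,3-butanedione, a reaction that would go to its central CH2.

**Step 6**
Reactants: 5 the tetraene; 10 2-[4-(benzyloxy)phenyl]-5-bromo-4H-pyran-4-one (2.2 equiv)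
Product: 14 4',4'''-di-O-benzyl-7-O-methylagathisflavone, via silyloxypyrylium triflate 11 (not isolated), via twofold conjugate adduct 12 (not isolated), via bis-pyranone diester 13 (not isolated)
Conditions: 10, Me3SiOTf (2.4 equiv), CH2Cl2, 0 °C → rt, 1 h; 5, −78 → 0 °C; concentrate; NaOMe (12 equiv), MeOH–THF, 0 → 50 °C; 1 M HCl
Reagents that add atoms: none
Why: Proposed new method: Me3SiOTf converts 10 into the 4-silyloxypyrylium salt 11, and the two electron-rich diene termini of 5 (first the unsubstituted C8'', then C8) add to its free α-position C6 in vinylogous Mukaiyama–Michael fashion, which sets C8''–C8a'' and C8–C8a and leaves the bromo silyl enol ethers of 12. Because a suprafacial cycloadduct would hold H-8a and Br-4a cis, with no anti-periplanar path for loss of HBr, and would be a positive-bromine 2-bromo-1,3-diketone, the [4+2] is finished on purpose in a second stage: methoxide desilylates 12, the epimerisable α-bromo ketones lose HBr by anti elimination to restore both pyranones in 13, and any material that has already collapsed to the bicycle re-enters this path by retro-Claisen opening. Ring A'' and then ring A close by 6-(enolexo)-exo-trig Claisen acylation, in which the pyranone dienolates formed by deprotonation at C8'' and C8 attack the ester carbons C5'' and C5 through C4a'' and C4a (the E-methoxyenoate already holds C5 cis to C8), and loss of methanol with dienone–phenol tautomerisation makes each closure irreversible. The closest known reactions are the Diels–Alder addition of 1-methoxy-1-silyloxy-3-oxy dienes to haloquinones with loss of HX and methanol, the Me3SiOTf-mediated addition of 1,3-bis(silyloxy)butadienes to chromones through benzopyrylium triflates, the base dehydrobromination of 3-bromochroman-4-ones and the Claisen-mode cyclisation of 3,5,7-triketo esters to acylphloroglucinols. The sp3 centres that appear at C8, C8a, C4a, C6'', C8a'' and C4a'' are all erased on aromatisation, and the only lasting stereoelement, the C8–C6'' axis, forms without control as the racemate. The step needs terminal (γ) rather than α attack of each dienolate and attack at C6 rather than C2 of the pyrylium ion; the oxygen on C7 and C7'' places the largest coefficient on C8 and C8'', the 2-aryl group blocks C2 and spreads its charge, and the bromine on C5 carries the oxidation level that lets C6 keep its ring oxygen and become C8a.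

**Step 7**
Reactants: 14 4',4'''-di-O-benzyl-7-O-methylagathisflavone
Product: 15 7-O-methylagathisflavone (target, racemic about the axis)
Conditions: H2 (1 atm), 10% Pd/C, THF–MeOH, rt
Reagents that add atoms: none
Why: Catalytic hydrogenolysis cleaves the two aryl benzyl ethers, while the flavone C2=C3 bonds, the methyl ether and the phenols are inert at this pressure and temperature.

**Compound list**
1 | methyl acetoacetate | COC(=O)CC(C)=O | starting material
2 | methyl (E)-4-bromo-3-methoxybut-2-enoate | CO/C(CBr)=C/C(=O)OC | starting material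
3 | dimethyl (2E)-5-acetyl-3-methoxyhex-2-enedioate (racemic) | CO/C(CC(C(C)=O)C(=O)OC)=C/C(=O)OC | intermediate
4 | dimethyl (2E)-3-methoxy-5-[1-(trimethylsilyloxy)ethylidene]hex-2-enedioate | CO/C(CC(C(=O)OC)=C(C)O[Si](C)(C)C)=C/C(=O)OC | intermediate
5 | (3Z)-1,3-dimethoxy-5-[methoxy(trimethylsilyloxy)methylidene]-1,6-bis(trimethylsilyloxy)hepta-1,3,6-triene (tetraene) | COC(O[Si](C)(C)C)=C/C(OC)=C/C(=C(OC)O[Si](C)(C)C)C(=C)O[Si](C)(C)C | intermediate
6 | (E)-4-(dimethylamino)but-3-en-2-one | CC(=O)/C=C/N(C)C | starting material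
7 | (Z)-3-bromo-4-(dimethylamino)but-3-en-2-one | CC(=O)/C(Br)=C/N(C)C | intermediate
8 | 4-(benzyloxy)benzoyl chloride | O=C(Cl)c1ccc(OCc2ccccc2)cc1 | starting material
9 | (Z)-1-[4-(benzyloxy)phenyl]-4-bromo-5-(dimethylamino)pent-4-ene-1,3-dione (not isolated) | CN(C)/C=C(Br)/C(=O)CC(=O)c1ccc(OCc2ccccc2)cc1 | intermediate
10 | 2-[4-(benzyloxy)phenyl]-5-bromo-4H-pyran-4-one | O=c1cc(-c2ccc(OCc3ccccc3)cc2)occ1Br | intermediate
11 | 2-[4-(benzyloxy)phenyl]-5-bromo-4-(trimethylsilyloxy)pyrylium trifluoromethanesulfonate (not isolated) | C[Si](C)(C)Oc1cc(-c2ccc(OCc3ccccc3)cc2)[o+]cc1Br.[O-]S(=O)(=O)C(F)(F)F | intermediate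
12 | twofold conjugate adduct: dimethyl (2E)-3-methoxyhex-2-enedioate carrying a 6-aryl-3-bromo-4-(trimethylsilyloxy)-2H-pyran-2-yl group on C4 and a 2-(same pyranyl)-1-(trimethylsilyloxy)ethylidene group on C5 (diastereomer mixture, centres transient, not isolated) | CO/C(=C/C(=O)OC)C(C1OC(c2ccc(OCc3ccccc3)cc2)=CC(O[Si](C)(C)C)=C1Br)C(C(=O)OC)=C(O[Si](C)(C)C)CC4OC(c5ccc(OCc6ccccc6)cc5)=CC(O[Si](C)(C)C)=C4Br | intermediate
13 | dimethyl (2E)-4-{6-[4-(benzyloxy)phenyl]-4-oxo-4H-pyran-2-yl}-5-({6-[4-(benzyloxy)phenyl]-4-oxo-4H-pyran-2-yl}acetyl)-3-methoxyhex-2-enedioate (not isolated) | CO/C(=C/C(=O)OC)C(c1cc(=O)cc(-c2ccc(OCc3ccccc3)cc2)o1)C(C(=O)OC)C(=O)Cc1cc(=O)cc(-c2ccc(OCc3ccccc3)cc2)o1 | intermediate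
14 | 4',4'''-di-O-benzyl-7-O-methylagathisflavone | COc1cc(O)c2c(=O)cc(-c3ccc(OCc4ccccc4)cc3)oc2c1-c1c(O)cc2oc(-c3ccc(OCc4ccccc4)cc3)cc(=O)c2c1O | intermediate
15 | 7-O-methylagathisflavone | COc1cc(O)c2c(=O)cc(-c3ccc(O)cc3)oc2c1-c1c(O)cc2oc(-c3ccc(O)cc3)cc(=O)c2c1O | target

**Step count**
Total steps: 7. Longest linear sequence: 5 steps (1, 2, 3, 6, 7).

**Steps most likely to fail**

**Step 6.**
- What may go wrong:
  - The hindered terminus C8 may react through its α-carbon instead.
  - The dihydropyranone may open by retro-oxa-Michael reaction, or give up bromine as positive halogen, before HBr is lost.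
  - The Claisen closure onto the poorly electrophilic methoxyenoate ester next to the crowded axis may stall.
- Fallback: known chemistry that sets out from 8 and comes back at 15.
  - The lithium dianion of commercial 2'-hydroxy-4',6'-dimethoxyacetophenone (LiHMDS, THF, −78 °C) is aroylated with 8 to give 1-[4-(benzyloxy)phenyl]-3-(2-hydroxy-4,6-dimethoxyphenyl)propane-1,3-dione F1.
  - p-TsOH in hot toluene cyclodehydrates this to 4'-(benzyloxy)-5,7-dimethoxyflavone F2.
  - NIS with TFA in MeCN iodinates the fully alkylated ring A at C8 to give 4'-(benzyloxy)-8-iodo-5,7-dimethoxyflavone F3.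
  - Miyaura borylation (B2pin2, PdCl2(dppf), KOAc, dioxane) gives 4'-(benzyloxy)-5,7-dimethoxyflavone-8-boronic acid pinacol ester F4.
  - In parallel, commercial apigenin is benzylated at O7 and O4' (BnBr, K2CO3, DMF) to 7,4'-di-O-benzylapigenin F5.
  - It is iodinated ortho to the chelated 5-hydroxyl (BnMe3NICl2, CaCO3, CH2Cl2–MeOH) to 7,4'-di-O-benzyl-6-iodoapigenin F6, then benzylated at O5 (BnBr, K2CO3, DMF, 60 °C) to 5,7,4'-tri-O-benzyl-6-iodoapigenin F7.
  - Suzuki–Miyaura coupling of the two halves (Pd(OAc)2, SPhos, K3PO4, toluene–water, 100 °C) gives 4',4''',5'',7''-tetra-O-benzyl-5,7-di-O-methylagathisflavone F8.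
  - BCl3 with pentamethylbenzene (CH2Cl2, −78 → 0 °C) removes the four benzyl groups and the chelation-activated 5-methyl ether. The 7-methyl ether stays in place, and the product is 15.

**Step 3.**
- What may go wrong:
  - Deprotonation at C8 may be incomplete.
  - C-silylation or hydrolysis on handling may occur.
  - The C7=C8 isomer with C6 and C6'' cis may form, which would open the way to electrocyclic ring closure.
- Fallback: sets out from 3 and comes back at 5. It treats the three sites by two different enolisation modes.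
  - Soft enolisation of the β-keto ester alone (Me3SiOTf 2.2 equiv, Et3N, Et2O, 0 °C) gives methyl (2E)-3-methoxy-5-[methoxy(trimethylsilyloxy)methylidene]-6-(trimethylsilyloxy)hepta-2,6-dienoate F9.
  - Only one hard enolisation is then left (LDA 1.1 equiv, THF, −78 °C, then TMSCl) to reach 5.

**Step 5.**
- What may go wrong:
  - The enolate may be O-acylated.
  - The amide base may consume the acid chloride.
  - The bromo enaminone may degrade under strong base.
- Fallback: sets out from 8 and comes back at 10.
  - 8 is reduced with LiAlH(OtBu)3 (THF, −78 °C) to 4-(benzyloxy)benzaldehyde F10, which can also be bought.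
  - A ZnCl2-catalysed hetero-Diels–Alder reaction with (E)-1-methoxy-3-(trimethylsilyloxy)buta-1,3-diene gives 2-[4-(benzyloxy)phenyl]-6-methoxy-4-(trimethylsilyloxy)-3,6-dihydro-2H-pyran F11.
  - TFA converts this into racemic 2-[4-(benzyloxy)phenyl]-2,3-dihydro-4H-pyran-4-one F12.
  - NBS (CH2Cl2, 0 °C) brominates the only enol-ether carbon, C5, to give 2-[4-(benzyloxy)phenyl]-5-bromo-2,3-dihydro-4H-pyran-4-one F13.
  - DDQ in hot dioxane dehydrogenates C2–C3, as in the flavanone to flavone oxidation, to give 10.

**Further compounds**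
F1 | step 6 | 1-[4-(benzyloxy)phenyl]-3-(2-hydroxy-4,6-dimethoxyphenyl)propane-1,3-dione | COc1cc(O)c(C(=O)CC(=O)c2ccc(OCc3ccccc3)cc2)c(OC)c1
F2 | step 6 | 4'-(benzyloxy)-5,7-dimethoxyflavone | COc1cc(OC)c2c(=O)cc(-c3ccc(OCc4ccccc4)cc3)oc2c1
F3 | step 6 | 4'-(benzyloxy)-8-iodo-5,7-dimethoxyflavone | COc1cc(OC)c2c(=O)cc(-c3ccc(OCc4ccccc4)cc3)oc2c1I
F4 | step 6 | 4'-(benzyloxy)-5,7-dimethoxyflavone-8-boronic acid pinacol ester | COc1cc(OC)c2c(=O)cc(-c3ccc(OCc4ccccc4)cc3)oc2c1B1OC(C)(C)C(C)(C)O1
F5 | step 6 | 7,4'-di-O-benzylapigenin | O=c1cc(-c2ccc(OCc3ccccc3)cc2)oc2cc(OCc3ccccc3)cc(O)c12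
F6 | step 6 | 7,4'-di-O-benzyl-6-iodoapigenin | O=c1cc(-c2ccc(OCc3ccccc3)cc2)oc2cc(OCc3ccccc3)c(I)c(O)c12
F7 | step 6 | 5,7,4'-tri-O-benzyl-6-iodoapigenin | O=c1cc(-c2ccc(OCc3ccccc3)cc2)oc2cc(OCc3ccccc3)c(I)c(OCc3ccccc3)c12
F8 | step 6 | 4',4''',5'',7''-tetra-O-benzyl-5,7-di-O-methylagathisflavone | COc1cc(OC)c2c(=O)cc(-c3ccc(OCc4ccccc4)cc3)oc2c1-c1c(OCc2ccccc2)cc2oc(-c3ccc(OCc4ccccc4)cc3)cc(=O)c2c1OCc1ccccc1
F9 | step 3 | methyl (2E)-3-methoxy-5-[methoxy(trimethylsilyloxy)methylidene]-6-(trimethylsilyloxy)hepta-2,6-dienoate | CO/C(=C/C(=O)OC)CC(=C(OC)O[Si](C)(C)C)C(=C)O[Si](C)(C)C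
F10 | step 5 | 4-(benzyloxy)benzaldehyde | O=Cc1ccc(OCc2ccccc2)cc1
F11 | step 5 | 2-[4-(benzyloxy)phenyl]-6-methoxy-4-(trimethylsilyloxy)-3,6-dihydro-2H-pyran | COC1C=C(O[Si](C)(C)C)CC(c2ccc(OCc3ccccc3)cc2)O1
F12 | step 5 | 2-[4-(benzyloxy)phenyl]-2,3-dihydro-4H-pyran-4-one (racemic) | O=C1C=COC(c2ccc(OCc3ccccc3)cc2)C1
F13 | step 5 | 2-[4-(benzyloxy)phenyl]-5-bromo-2,3-dihydro-4H-pyran-4-one (racemic) | O=C1CC(c2ccc(OCc3ccccc3)cc2)OC=C1Br
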